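**Plan**
- Retrosynthesis: the two angelates are cut last, the C2 and C6 carbinols go back to ketones, and the cycloheptene is cut at C6–C7 and C1–C10 (C1 = quaternary ring-fusion carbon, C5 = ring-fusion CH, C4 = tertiary carbinol).
- Enabling feature: the arc C7–C8(Me)=C9–C10 touches the rest only at C6 and C1, and C6 bears oxygen and is joined through C5 to C1. At the enol level (C5=C6) the seven-membered ring is therefore a 1,4-cycloheptadiene, the product of a cis-divinylcyclopropane rearrangement between a cyclopentenyl acylsilane (C6, C5=C1) and 2-oxidobutadiene (C7–C10).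
- Forward order: the cyclopentene comes first, by ozonolysis/aldol ring contraction of (S)-terpinen-4-ol, γ-hydroxylation at C2 and a temporary silylene ring. The cycloheptene follows in the key step, and the C8 oxygen is exchanged for methyl through the enol triflate.
- Stereochemistry: C4 comes from terpinen-4-ol. The C2 hydroxyl is first placed cis to the C4 hydroxyl so that the silylene bridge blocks the β face and sends C10 to the α face of C1. C5 is set by α-face protonation, C2 and C6 together by hydride delivery from the 4β-hydroxyl, and the Z esters come from angelic acid.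

Key step: step 8

Remark: β is the face of the angular methyl on C1; C2–C3–C4 complete the five-membered ring and C6–C7–C8(Me)=C9–C10 the seven-membered ring ("dauc-8-ene" numbering); (S)-terpinen-4-ol is assumed to be used in enantiopure form.

**Route**

Step 1
Reactants: 1 (S)-terpinen-4-ol
Product: 3 (S)-3-hydroxy-6-oxo-3-(propan-2-yl)heptanal, via ozonide 2 (not isolated)
Conditions: O3, CH2Cl2, −78 °C; then Me2S, −78 °C → rt
Reagents that add atoms: ozone, [O-][O+]=O
Why: Ozonolysis with reductive work-up cleaves the single trisubstituted alkene to a methyl ketone and an aldehyde and does not touch the tertiary carbinol stereocentre (C4 of the target).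

Step 2
Reactants: 3 (S)-3-hydroxy-6-oxo-3-(propan-2-yl)heptanal
Product: 5 (R)-5-hydroxy-2-methyl-5-(propan-2-yl)cyclopent-1-ene-1-carbaldehyde, via aldol adduct 4 (not isolated)
Conditions: piperidine (cat.), AcOH (cat.), benzene, 60–80 °C
Reagents that add atoms: none
Why: Amine–acid catalysed intramolecular aldol condensation (the enamine of the aldehyde attacks the methyl ketone to close the five-membered ring, then dehydration into conjugation) should give the cyclopentene carbaldehyde, as known for related terpene-derived keto aldehydes, without involving the carbinol centre.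

Step 3
Reactants: 5 (R)-5-hydroxy-2-methyl-5-(propan-2-yl)cyclopent-1-ene-1-carbaldehyde
Product: 6 (R)-3-methyl-1-(propan-2-yl)-2-[(triisopropylsilyloxy)methylidene]cyclopent-3-en-1-ol (enol ether geometry not controlled)
Conditions: TIPSOTf, Et3N, CH2Cl2, −78 °C → 0 °C
Reagents that add atoms: triisopropylsilyl triflate, CC(C)[Si](OS(=O)(=O)C(F)(F)F)(C(C)C)C(C)C
Why: Vinylogous silyl enol ether formation by soft enolisation should remove a ring C2 proton to give the extended dienol ether with the more substituted endocyclic C1=C2 alkene, while the bulky silyl triflate leaves the hindered tertiary hydroxyl free; no stereocentre is formed.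

Step 4
Reactants: 6 triisopropylsilyl dienol ether
Product: 8 (3R,5R)-3,5-dihydroxy-2-methyl-5-(propan-2-yl)cyclopent-1-ene-1-carbaldehyde (hydroxyls cis), via epoxide 7 (not isolated)
Conditions: dimethyldioxirane, acetone/CH2Cl2, −78 °C → −40 °C; then Et3N·3HF, THF, 0 °C
Reagents that add atoms: dimethyldioxirane, CC1(C)OO1
Why: Vinylogous Rubottom oxidation: the dioxirane should epoxidise the distal C1=C2 bond on the face of the tertiary hydroxyl (hydrogen bonding, and anti to the isopropyl group), and push from the silyloxy group opens the epoxide to the γ-hydroxy enal, so the new C2 hydroxyl is cis to the C4 hydroxyl.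

Step 5
Reactants: 8 cis-diol enal
Product: 9 3,5-O-(di-tert-butylsilanediyl) ether of 8 (2,4-dioxa-3-silabicyclo[3.2.1]oct-6-ene-6-carbaldehyde)
Conditions: tBu2Si(OTf)2, 2,6-lutidine, CH2Cl2, 0 °C → rt
Reagents that add atoms: di-tert-butylsilyl bis(triflate), CC(C)(C)[Si](OS(=O)(=O)C(F)(F)F)(OS(=O)(=O)C(F)(F)F)C(C)(C)C
Why: Cyclic silylene protection is possible only for the cis-1,3-diol and installs the temporary ring that covers the β face of the cyclopentene.

Step 6
Reactants: 9 silylene enal
Product: 10 (dimethylphenylsilyl)carbinol of 9 (both epimers at the new carbinol carbon C6)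
Conditions: PhMe2SiLi, THF, −78 °C; aqueous NH4Cl at −78 °C
Reagents that add atoms: (dimethylphenylsilyl)lithium, [Li][Si](C)(C)c1ccccc1
Why: Carbonyl addition of the silyl anion should occur 1,2 because the β-carbon is fully substituted, and cold quenching prevents Brook rearrangement; the new carbinol centre forms unselectively and is removed in step 7.

Step 7
Reactants: 10 α-silyl carbinol
Product: 11 acylsilane: (dimethylphenylsilyl) ketone on C6 of the silylene-bridged 2-methylcyclopentene
Conditions: (COCl)2, DMSO, CH2Cl2, −78 °C; Et3N, −78 °C → −20 °C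
Reagents that add atoms: none
Why: Swern oxidation converts α-hydroxysilanes to acylsilanes at low temperature without Brook rearrangement and leaves the silylene intact.

Step 8
Reactants: 11 acylsilane; 12 2-(trimethylsilyloxy)buta-1,3-diene
Product: 17 bicyclic enol triflate (6-dimethylphenylsilyloxy 5-ene; 8-triflyloxy 8-ene; 2β,4β-silylene; C10 α on C1), via lithium dienolate 13 (not isolated), via alkoxide 14 (not isolated), via cyclopropanolate 15 (not isolated), via cycloheptadienolate 16 (not isolated)
Conditions: 12, MeLi, THF, 0 °C; cool to −80 °C, add 11; −80 °C → −30 °C; then PhNTf2, −30 °C → 0 °C; aqueous NH4Cl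
Reagents that add atoms: N-phenylbis(trifluoromethanesulfonimide), O=S(=O)(N(c1ccccc1)S(=O)(=O)C(F)(F)F)C(F)(F)F
Why: Dienolate 13 adds to the acylsilane carbonyl (C6–C7 bond, alkoxide 14); a 1,2-Brook shift of silicon from C6 to oxygen then makes C6 carbanionic and it closes at once on the ketone carbonyl by 3-exo-trig attack to the cis-1,2-dialkenylcyclopropanolate 15, whose ring strain and alkoxide drive an anionic oxy-Cope shift that forms C1–C10 and gives the regiodefined C8–C9 enolate 16, trapped as triflate 17. The closest known reaction type is the Brook rearrangement-mediated (3+4) annulation of β-substituted acryloylsilanes with lithium enolates of alkenyl methyl ketones; here the acylsilane alkene is the ring C5=C1 bond, so the shift creates the quaternary C1. The seven-membered ring closes by the (3,3)-sigmatropic shift through a six-centre boat transition state with both alkenyl arms over the cyclopropane, the only geometry that gives the cis,cis-1,4-cycloheptadiene. C1 is the only new stereocentre: the silylene bridge spanning C2 and C4 covers the β face of the cyclopentene, so C10 should bond to C1 from the α face, anti to the adjacent C2 oxygen, and a cyclopropanolate that would need the β face is expected to revert through the siloxyallyl anion. The step needs 1,2- and not 1,4-addition (fully substituted C1, high carbonyl reactivity of acylsilanes), a cis cyclopropanolate (lithium-bridged silyl transfer) and no β-elimination of the C2 silyloxy group (the charge is trapped at C6 as it forms).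

Step 9
Reactants: 17 bicyclic enol triflate
Product: 18 dauca-5,8-diene-2β,4β,6-triol 2,4-O-(di-tert-butylsilanediyl) 6-O-(dimethylphenylsilyl) ether
Conditions: MeZnCl, Pd(PPh3)4 (5 mol %), THF, rt
Reagents that add atoms: methylzinc chloride, C[Zn]Cl
Why: Negishi coupling of the enol triflate is regio-retentive, so the methyl group is placed on C8 with the C8=C9 alkene fixed by the preceding sigmatropic shift, and the silyl enol ether and silylene are inert to the organozinc.

Step 10
Reactants: 18 silyl enol ether diene
Product: 20 2β,4β-dihydroxydauc-8-en-6-one (5α-H, trans-fused), via silylene ketone 19 (not isolated)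
Conditions: HF·pyridine, pyridine, THF, 0 °C → rt
Reagents that add atoms: none
Why: Desilylation should cleave the labile dimethylphenylsilyl enol ether first, so that C5 is protonated on the α face opposite the silylene bridge to give the trans-fused ketone 19 (also expected to be the thermodynamic isomer, C6 trans to the isopropyl group), and then remove the silylene.

Step 11
Reactants: 20 2β,4β-dihydroxydauc-8-en-6-one
Product: 21 4β-hydroxydauc-8-ene-2,6-dione
Conditions: Dess–Martin periodinane, NaHCO3, CH2Cl2, 0 °C → rt
Reagents that add atoms: none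
Why: Buffered Dess–Martin oxidation converts the only oxidisable (secondary, C2) alcohol to the ketone without base that could trigger retro-aldol cleavage of the tertiary β-hydroxy ketone, and erases the provisional C2 stereocentre.

Step 12
Reactants: 21 4β-hydroxydauc-8-ene-2,6-dione
Product: 22 (1R,2S,4R,5S,6S)-dauc-8-ene-2α,4β,6α-triol
Conditions: Me4NBH(OAc)3 (excess), MeCN/AcOH, −30 °C → 0 °C
Reagents that add atoms: none
Why: Evans–Saksena reduction: the 4β-hydroxyl exchanges onto boron and should deliver hydride intramolecularly to the β faces of both β-carbonyl groups (C2 across the five-membered ring, C6 through a six-membered chair), so both new hydroxyls are α (1,3-anti to the tertiary hydroxyl), while undirected reduction by the triacetoxyborohydride is slow.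

Step 13
Reactants: 22 dauc-8-ene-2α,4β,6α-triol; 23 angelic acid ((Z)-2-methylbut-2-enoic acid), of which two molecules are incorporated
Product: 25 2α,6α-bis(angeloyloxy)dauc-8-en-4β-ol (1R,2S,4R,5S,6S; the target), via mixed anhydride 24 (not isolated)
Conditions: 23 (5 equiv), 2,4,6-trichlorobenzoyl chloride (5 equiv), Et3N, toluene, rt; then 22, 80 °C, until both secondary hydroxyls are acylated
Reagents that add atoms: angelic acid (the second molecule of 23, which supplies the second angeloyl group), C/C=C(/C)C(=O)O
Why: Yamaguchi-type mixed-anhydride esterification without a nucleophilic amine catalyst should transfer one angeloyl group from each of two molecules of anhydride 24 to the C2 and C6 secondary alcohols, leave the hindered tertiary hydroxyl free and keep the Z geometry of the angelate (no isomerisation to tiglate).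

**Compound list**

1 | (S)-terpinen-4-ol | CC1=CC[C@](O)(C(C)C)CC1 | starting material
2 | ozonide of 1 | CC12CC[C@@](O)(C(C)C)CC(OO1)O2 | intermediate (not isolated)
3 | (S)-3-hydroxy-6-oxo-3-(propan-2-yl)heptanal | CC(=O)CC[C@@](O)(C(C)C)CC=O | intermediate
4 | aldol adduct, 2,5-dihydroxy-2-methyl-5-(propan-2-yl)cyclopentane-1-carbaldehyde | O=CC1C(C)(O)CC[C@@]1(O)C(C)C | intermediate (not isolated)
5 | (R)-5-hydroxy-2-methyl-5-(propan-2-yl)cyclopent-1-ene-1-carbaldehyde | O=CC1=C(C)CC[C@@]1(O)C(C)C | intermediate
6 | triisopropylsilyl dienol ether of 5 | CC(C)[Si](C(C)C)(C(C)C)OC=C1C(C)=CC[C@@]1(O)C(C)C | intermediate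
7 | C1–C2 epoxide of 6 on the hydroxyl face | CC(C)[Si](C(C)C)(C(C)C)OC=C1[C@]2(C)O[C@@H]2C[C@@]1(O)C(C)C | intermediate (not isolated)
8 | (3R,5R)-3,5-dihydroxy-2-methyl-5-(propan-2-yl)cyclopent-1-ene-1-carbaldehyde | O=CC1=C(C)[C@H](O)C[C@@]1(O)C(C)C | intermediate
9 | di-tert-butylsilylene ether of 8 | O=CC1=C(C)[C@H](O[Si]2(C(C)(C)C)C(C)(C)C)C[C@@]1(O2)C(C)C | intermediate
10 | (dimethylphenylsilyl)carbinol of 9 | C[Si](C)(c1ccccc1)C(O)C1=C(C)[C@H](O[Si]2(C(C)(C)C)C(C)(C)C)C[C@@]1(O2)C(C)C | intermediate
11 | acylsilane | C[Si](C)(c1ccccc1)C(=O)C1=C(C)[C@H](O[Si]2(C(C)(C)C)C(C)(C)C)C[C@@]1(O2)C(C)C | intermediate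
12 | 2-(trimethylsilyloxy)buta-1,3-diene | C=CC(=C)O[Si](C)(C)C | starting material
13 | lithium buta-1,3-dien-2-olate | C=CC(=C)O[Li] | intermediate (not isolated)
14 | lithium alkoxide from 1,2-addition | C[Si](C)(c1ccccc1)C(O[Li])(CC(=O)C=C)C1=C(C)[C@H](O[Si]2(C(C)(C)C)C(C)(C)C)C[C@@]1(O2)C(C)C | intermediate (not isolated)
15 | cis-1-siloxy-2-vinyl-1-cyclopentenylcyclopropan-2-olate | C[Si](C)(c1ccccc1)O[C@]1(C[C@]1(O[Li])C=C)C3=C(C)[C@H](O[Si]2(C(C)(C)C)C(C)(C)C)C[C@@]3(O2)C(C)C | intermediate (not isolated)
16 | lithium cycloheptadienolate | C[Si](C)(c1ccccc1)OC1=C2[C@](O[Si]3(C(C)(C)C)C(C)(C)C)(C(C)C)C[C@@H](O3)[C@]2(C)CC=C(O[Li])C1 | intermediate (not isolated)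
17 | bicyclic enol triflate | C[Si](C)(c1ccccc1)OC1=C2[C@](O[Si]3(C(C)(C)C)C(C)(C)C)(C(C)C)C[C@@H](O3)[C@]2(C)CC=C(OS(=O)(=O)C(F)(F)F)C1 | intermediate
18 | C8-methyl silyl enol ether diene | C[Si](C)(c1ccccc1)OC1=C2[C@](O[Si]3(C(C)(C)C)C(C)(C)C)(C(C)C)C[C@@H](O3)[C@]2(C)CC=C(C)C1 | intermediate
19 | 2β,4β-O-(di-tert-butylsilanediyl)dauc-8-en-6-one (trans-fused) | O=C1CC(C)=CC[C@@]2(C)[C@H](O[Si]3(C(C)(C)C)C(C)(C)C)C[C@@](O3)(C(C)C)[C@H]12 | intermediate (not isolated)
20 | 2β,4β-dihydroxydauc-8-en-6-one | O=C1CC(C)=CC[C@@]2(C)[C@H](O)C[C@@](O)(C(C)C)[C@H]12 | intermediate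
21 | 4β-hydroxydauc-8-ene-2,6-dione | O=C1CC(C)=CC[C@@]2(C)C(=O)C[C@@](O)(C(C)C)[C@H]12 | intermediate
22 | dauc-8-ene-2α,4β,6α-triol | O[C@H]1CC(C)=CC[C@@]2(C)[C@@H](O)C[C@@](O)(C(C)C)[C@H]12 | intermediate
23 | angelic acid | C/C=C(/C)C(=O)O | starting material
24 | angelic 2,4,6-trichlorobenzoic anhydride | C/C=C(/C)C(=O)OC(=O)c1c(Cl)cc(Cl)cc1Cl | intermediate (not isolated)
25 | 2α,6α-bis(angeloyloxy)dauc-8-en-4β-ol | C/C=C(/C)C(=O)O[C@H]1CC(C)=CC[C@@]2(C)[C@@H](OC(=O)/C(C)=C\C)C[C@@](O)(C(C)C)[C@H]12 | target

**Step count and risks**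

Total: 13 steps. Longest linear sequence: 13 steps (1 → 25); 12 and 23 enter as purchased.

Steps most likely to fail:

1. Step 8. After the Brook shift the siloxyallyl anion may not rearrange at the fully substituted C1 terminus, because the boat transition state carries the C1 methyl group inside. It could then close a five-membered ring, collapse to open-chain products, eliminate the C2 silyloxy oxygen, or react with poor facial selectivity at C1. The fallback builds the ring stepwise, sets out from 11 and returns at 19. Hosomi–Sakurai conjugate allylation of the acylsilane (allyltrimethylsilane, TiCl4, CH2Cl2, −78 °C) should add the allyl group to C1 on the α face, anti to the silylene, and give the β-allyl acylsilane F1. K2CO3 in aqueous MeOH converts the acylsilane to the aldehyde F2 and equilibrates C5 so that the formyl group is trans to the allyl and isopropyl groups. 2-Methylallylmagnesium chloride (THF, −78 °C) gives the homoallylic alcohol F3 as both C6 epimers. Ring-closing metathesis with the second-generation Grubbs catalyst (CH2Cl2, 40 °C) forms C8=C9 and gives the trans-fused bicyclic alcohol F4. Dess–Martin oxidation then gives silylene ketone 19, which is desilylated as in step 10.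

2. Step 4. Epoxidation may occur at the enol ether bond under direction by the allylic hydroxyl (oxygen at C5 instead of C2). Step 3 may have enolised toward the methyl group, facial selectivity may be poor, or the γ-hydroxyl may be lost by elimination to a cyclopentadiene. The fallback places the oxygen on the cyclohexene before ring contraction, sets out from 1 and returns at 8. Allylic oxidation with SeO2 (cat.) and t-BuOOH in CH2Cl2 at the ring methylene next to the methyl-bearing alkene carbon should give the cis-diol F5, with oxygen delivered on the hydroxyl face through the selenite ester of the tertiary alcohol; any trans isomer is separated. Ozonolysis (ozonide F6, then Me2S) gives the hydroxy keto aldehyde F7. Piperidine/AcOH aldol condensation through the aldol adduct F8 then gives 8.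

3. Step 12. Once boron is tied between O4 and O6 the second carbonyl may not be reduced by internal delivery. External hydride may attack C2 from the α face, the tertiary β-hydroxy diketone may undergo retro-aldol cleavage or dehydration, and C8=C9 may move into conjugation with the C6 ketone. The fallback reduces the two carbonyls one at a time, sets out from 20 and returns at 22. Evans–Saksena reduction of 20 (Me4NBH(OAc)3, MeCN/AcOH) reduces only C6 and gives the 2β,4β,6α-triol F9. TBSCl and imidazole silylate the less hindered C6 hydroxyl to give silyl ether F10. Dess–Martin oxidation gives the C2 ketone F11. A second hydroxyl-directed reduction gives the 2α-alcohol F12, and TBAF returns triol 22.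

Further compounds
F1 | step 8 | β-allyl acylsilane | C[Si](C)(c1ccccc1)C(=O)[C@@H]1[C@@](C)(CC=C)[C@H](O[Si]2(C(C)(C)C)C(C)(C)C)C[C@@]1(O2)C(C)C
F2 | step 8 | allyl aldehyde | O=C[C@@H]1[C@@](C)(CC=C)[C@H](O[Si]2(C(C)(C)C)C(C)(C)C)C[C@@]1(O2)C(C)C
F3 | step 8 | homoallylic alcohol (C6 epimers) | C=C(C)CC(O)[C@@H]1[C@@](C)(CC=C)[C@H](O[Si]2(C(C)(C)C)C(C)(C)C)C[C@@]1(O2)C(C)C
F4 | step 8 | trans-fused bicyclic alcohol (C6 epimers) | OC1CC(C)=CC[C@@]2(C)[C@H](O[Si]3(C(C)(C)C)C(C)(C)C)C[C@@](O3)(C(C)C)[C@H]12
F5 | step 4 | cis-2-methyl-5-(propan-2-yl)cyclohex-2-ene-1,5-diol | CC1=CC[C@](O)(C(C)C)C[C@H]1O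
F6 | step 4 | ozonide of F5 | CC12[C@H](O)C[C@@](O)(C(C)C)CC(OO1)O2
F7 | step 4 | 3,5-dihydroxy-6-oxo-3-(propan-2-yl)heptanal | CC(=O)[C@H](O)C[C@@](O)(C(C)C)CC=O
F8 | step 4 | aldol adduct of F7 | O=CC1C(C)(O)[C@H](O)C[C@@]1(O)C(C)C
F9 | step 12 | dauc-8-ene-2β,4β,6α-triol | O[C@H]1CC(C)=CC[C@@]2(C)[C@H](O)C[C@@](O)(C(C)C)[C@H]12
F10 | step 12 | 6-O-TBS ether of F9 | CC(C)(C)[Si](C)(C)O[C@H]1CC(C)=CC[C@@]2(C)[C@H](O)C[C@@](O)(C(C)C)[C@H]12
F11 | step 12 | 6α-(TBS-oxy)-4β-hydroxydauc-8-en-2-one | CC(C)(C)[Si](C)(C)O[C@H]1CC(C)=CC[C@@]2(C)C(=O)C[C@@](O)(C(C)C)[C@H]12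
F12 | step 12 | 6-O-TBS ether of triol 22 | CC(C)(C)[Si](C)(C)O[C@H]1CC(C)=CC[C@@]2(C)[C@@H](O)C[C@@](O)(C(C)C)[C@H]12
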